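## Retrosynthetic overview

1. The hydroquinone is made last from phenol 26 (para-oxidation, then reduction); 26 is split at C9–C10 (sp3–sp2 coupling) into vinyl iodide 11 and diene 24.
2. East half: 11 comes from alkyne 9 (carboalumination), 9 from 3-acetyloxolane 7 (Baeyer–Villiger), and 7 from diol 3 and ynal 4 by an enantioselective Prins cyclization with pinacol ring contraction (oxan-4-yl cation to oxolane), which sets both ring stereocentres.
3. West half: 24 comes from ortho-C-allylation of o-cresol with bromide 20; 20 comes from a vinylogous Mukaiyama aldol of enynal 13 with dienolate 16, which sets C5 and the 2E alkene; the 6E alkene is bought with 12.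
4. Ring order: the oxolane is formed first (step 2, through a transient oxane); the benzene ring comes from o-cresol and is only oxidised at the end.

Assumption: 3-hydroxy-3-methylbutan-2-one, 3-(trimethylsilyl)prop-2-ynal and (2E)-3-methylpent-2-en-4-yn-1-ol are taken as purchasable.

## Route

Step 1
Reactants: 1 3-hydroxy-3-methylbutan-2-one; 2 vinylmagnesium bromide
Product: 3 rac-2,3-dimethylpent-4-ene-2,3-diol
Conditions: 2 (2.5 equiv), THF, 0 °C to rt; aq. NH4Cl
Reagents that add atoms: none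
Why: Grignard 1,2-addition to the α-hydroxy ketone (the first equivalent is consumed by the OH); the new carbinol centre is racemic and is erased in step 2.

Step 2
Reactants: 3 rac-2,3-dimethylpent-4-ene-2,3-diol; 4 3-(trimethylsilyl)prop-2-ynal
Product: 7 1-{(3S,5S)-2,2-dimethyl-5-[(trimethylsilyl)ethynyl]oxolan-3-yl}ethan-1-one, via oxocarbenium ion 5 (not isolated), via oxan-4-yl cation 6 (not isolated)
Conditions: chiral confined imidodiphosphorimidate (IDPi) Brønsted acid (5 mol%, enantiomer chosen by screening for the 3S,5S product), 5 Å MS, CHCl3, −30 °C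
Reagents that add atoms: none
Why: Proposed new method: a catalytic enantioselective, enantioconvergent Prins cyclization–pinacol ring contraction in which the acid condenses 3 and 4 to the E-oxocarbenium/IDPi ion pair 5, the vinyl group attacks one face in a chair (6-endo Prins) to give cation 6, and a 1,2-shift of the ring C–CMe2(O) bond to the cationic carbon (driven by C=O formation) contracts the oxane to the cis-3-acetyl-5-alkynyloxolane; the chiral anion sets C5 in the C–C bond formation, the shift relays it to C3 (cis), and because the carbinol centre of rac-3 is destroyed both enantiomers can converge; the closest known reactions are the SnCl4-promoted Prins–pinacol rearrangement of allylic diol acetals to cis-3-acyl-tetrahydrofurans (racemic or substrate-controlled) and IDPi-catalysed asymmetric Prins cyclizations.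

Step 3
Reactants: 7 1-{(3S,5S)-2,2-dimethyl-5-[(trimethylsilyl)ethynyl]oxolan-3-yl}ethan-1-one
Product: 8 (3S,5S)-2,2-dimethyl-5-[(trimethylsilyl)ethynyl]oxolan-3-yl acetate
Conditions: mCPBA, NaHCO3, CH2Cl2, rt
Reagents that add atoms: mCPBA, OOC(=O)c1cccc(Cl)c1
Why: Baeyer–Villiger oxidation; the secondary ring carbon migrates in preference to methyl with retention, so C3 keeps its configuration, and the silyl alkyne is inert to the peracid.

Step 4
Reactants: 8 (3S,5S)-2,2-dimethyl-5-[(trimethylsilyl)ethynyl]oxolan-3-yl acetate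
Product: 9 (3S,5S)-5-ethynyl-2,2-dimethyloxolan-3-ol
Conditions: K2CO3 (cat.), MeOH, rt
Reagents that add atoms: none
Why: Methanolysis of the acetate and protodesilylation of the alkynylsilane occur together under the same mild base; no stereocentre is touched.

Step 5
Reactants: 9 (3S,5S)-5-ethynyl-2,2-dimethyloxolan-3-ol
Product: 11 (3S,5S)-5-[(1E)-1-iodoprop-1-en-2-yl]-2,2-dimethyloxolan-3-ol, via alkenylalane 10 (not isolated)
Conditions: AlMe3 (3.5 equiv), Cp2ZrCl2 (0.3 equiv), CH2Cl2, 0 °C to rt; then I2, THF, −30 to 0 °C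
Reagents that add atoms: trimethylaluminium, C[Al](C)C; iodine, II
Why: Negishi zirconium-catalysed carboalumination adds Me–Al syn with methyl on the internal carbon (the OH is carried as its aluminium alkoxide), and iodinolysis with retention gives the E-vinyl iodide that fixes the 10E alkene.

Step 6
Reactants: 12 (2E)-3-methylpent-2-en-4-yn-1-ol
Product: 13 (2E)-3-methylpent-2-en-4-ynal
Conditions: activated MnO2, CH2Cl2, rt; used as a solution
Reagents that add atoms: none
Why: Selective MnO2 oxidation of the allylic alcohol with retention of the E geometry that becomes the 6E alkene.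

Step 7
Reactants: 14 methyl 3-methylbut-2-enoate
Product: 16 tert-butyl[(1-methoxy-3-methylbuta-1,3-dien-1-yl)oxy]dimethylsilane, via lithium dienolate 15 (not isolated)
Conditions: LDA, THF/DMPU, −78 °C; TBSCl
Reagents that add atoms: tert-butyldimethylsilyl chloride, CC(C)(C)[Si](C)(C)Cl
Why: γ-Deprotonation of the enoate and O-silylation give the silyl dienol ether (ketene acetal geometry is not stereochemically relevant).

Step 8
Reactants: 13 (2E)-3-methylpent-2-en-4-ynal; 16 tert-butyl[(1-methoxy-3-methylbuta-1,3-dien-1-yl)oxy]dimethylsilane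
Product: 17 methyl (2E,5S,6E)-5-hydroxy-3,7-dimethylnona-2,6-dien-8-ynoate
Conditions: SiCl4 (1.2 equiv), Denmark binaphthyldiamine bisphosphoramide (2 mol%, the enantiomer giving Si-face attack, (S,S) by the published model), i-Pr2NEt (10 mol%), CH2Cl2, −78 °C; aq. KF/NaHCO3
Reagents that add atoms: none
Why: Lewis-base-activated SiCl4 vinylogous Mukaiyama aldol, which is γ-selective and gives the E-enoate; attack on the Si face of the conjugated aldehyde sets C5 as S.

Step 9
Reactants: 17 methyl (2E,5S,6E)-5-hydroxy-3,7-dimethylnona-2,6-dien-8-ynoate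
Product: 18 (2E,5S,6E)-3,7-dimethylnona-2,6-dien-8-yne-1,5-diol
Conditions: DIBAL-H (3.3 equiv), CH2Cl2, −78 °C; Rochelle salt
Reagents that add atoms: none
Why: 1,2-Reduction of the enoate to the allylic alcohol; the alkyne and both alkenes are untouched at −78 °C.

Step 10
Reactants: 18 (2E,5S,6E)-3,7-dimethylnona-2,6-dien-8-yne-1,5-diol
Product: 19 (3E,5S,7E)-9-bromo-3,7-dimethylnona-3,7-dien-1-yn-5-ol
Conditions: CBr4 (1.05 equiv), PPh3 (1.05 equiv), 2,6-lutidine, CH2Cl2, −40 °C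
Reagents that add atoms: carbon tetrabromide, BrC(Br)(Br)Br
Why: Appel bromination; the unhindered primary allylic alcohol reacts much faster than the secondary one at low temperature and without allylic transposition.

Step 11
Reactants: 19 (3E,5S,7E)-9-bromo-3,7-dimethylnona-3,7-dien-1-yn-5-ol
Product: 20 (3E,5S,7E)-9-bromo-3,7-dimethylnona-3,7-dien-1-yn-5-yl acetate
Conditions: Ac2O, i-Pr2NEt, DMAP (5 mol%), CH2Cl2, 0 °C, 30 min
Reagents that add atoms: acetic anhydride, CC(=O)OC(C)=O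
Why: DMAP-catalysed O-acetylation with retention at C5; the non-nucleophilic base and short time spare the allylic bromide.

Step 12
Reactants: 20 (3E,5S,7E)-9-bromo-3,7-dimethylnona-3,7-dien-1-yn-5-yl acetate; 21 2-methylphenol
Product: 23 (3E,5S,7E)-9-(2-hydroxy-3-methylphenyl)-3,7-dimethylnona-3,7-dien-1-yn-5-yl acetate, via sodium 2-methylphenolate 22 (not isolated)
Conditions: 21 (3 equiv), NaH (2.8 equiv), toluene, 0 °C; then 20, rt
Reagents that add atoms: none
Why: Ortho-selective C-allylation of a sodium phenoxide as a tight ion pair in a non-polar solvent (SN2 at the primary allylic carbon, 2E retained); C6 is the only free ortho position and no free hydride is left to touch the alkyne or acetate.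

Step 13
Reactants: 23 (3E,5S,7E)-9-(2-hydroxy-3-methylphenyl)-3,7-dimethylnona-3,7-dien-1-yn-5-yl acetate
Product: 24 (3E,5S,7E)-9-(2-hydroxy-3-methylphenyl)-3,7-dimethylnona-1,3,7-trien-5-yl acetate
Conditions: H2 (1 atm), Lindlar catalyst, quinoline, EtOAc, rt, stopped at 1 equiv
Reagents that add atoms: none
Why: Lindlar semihydrogenation of the terminal alkyne to the vinyl group; trisubstituted alkenes and the acetate are not reduced.

Step 14
Reactants: 24 (3E,5S,7E)-9-(2-hydroxy-3-methylphenyl)-3,7-dimethylnona-1,3,7-trien-5-yl acetate; 11 (3S,5S)-5-[(1E)-1-iodoprop-1-en-2-yl]-2,2-dimethyloxolan-3-ol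
Product: 26 (2E,5S,6E,10E)-1-(2-hydroxy-3-methylphenyl)-11-[(2S,4S)-4-hydroxy-5,5-dimethyloxolan-2-yl]-3,7-dimethyldodeca-2,6,10-trien-5-yl acetate, via B-alkyl-9-BBN adduct 25 (not isolated)
Conditions: 24, 9-BBN (2.3 equiv), THF, 0 °C to rt; trace H2O; then 11, Pd(dppf)Cl2 (5 mol%), AsPh3 (10 mol%), Cs2CO3, DMF/H2O, rt
Reagents that add atoms: none
Why: 9-BBN hydroborates only the monosubstituted terminal alkene of the diene (anti-Markovnikov; the phenol is carried as its borinate), and the B-alkyl Suzuki–Miyaura coupling joins C9 to C10 with retention of the E-vinyl iodide geometry, fast enough at rt to outrun ionisation of the hindered allylic acetate.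

Step 15
Reactants: 26 (2E,5S,6E,10E)-1-(2-hydroxy-3-methylphenyl)-11-[(2S,4S)-4-hydroxy-5,5-dimethyloxolan-2-yl]-3,7-dimethyldodeca-2,6,10-trien-5-yl acetate
Product: 28 (2E,5S,6E,10E)-1-(2,5-dihydroxy-3-methylphenyl)-11-[(2S,4S)-4-hydroxy-5,5-dimethyloxolan-2-yl]-3,7-dimethyldodeca-2,6,10-trien-5-yl acetate, via benzoquinone 27 (not isolated)
Conditions: Fremy's salt (2.5 equiv), KH2PO4, acetone/H2O, rt; then Na2S2O4 (aq.) in the same flask, under Ar
Reagents that add atoms: potassium nitrosodisulfonate (Fremy's salt), [K+].[K+].[O]N(S(=O)(=O)[O-])S(=O)(=O)[O-]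
Why: Teuber oxidation of the 2,6-disubstituted phenol gives the para-quinone without touching the alkenes, the acetate or the free alcohol, and dithionite reduces it to the hydroquinone.

## Compound list

1 | 3-hydroxy-3-methylbutan-2-one | CC(=O)C(C)(C)O | starting material
2 | vinylmagnesium bromide | C=C[Mg]Br | starting material
3 | rac-2,3-dimethylpent-4-ene-2,3-diol | C=CC(C)(O)C(C)(C)O | intermediate
4 | 3-(trimethylsilyl)prop-2-ynal | C[Si](C)(C)C#CC=O | starting material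
5 | (E)-(3-hydroxy-2,3-dimethylpent-4-en-2-yl)[3-(trimethylsilyl)prop-2-yn-1-ylidene]oxidanium (IDPi ion pair; carbinol centre racemic) | C=CC(C)(O)C(C)(C)/[O+]=C/C#C[Si](C)(C)C | intermediate
6 | (2S)-5-hydroxy-5,6,6-trimethyl-2-[(trimethylsilyl)ethynyl]oxan-4-ylium (carbinol centre either configuration) | C[Si](C)(C)C#C[C@@H]1C[CH+]C(C)(O)C(C)(C)O1 | intermediate
7 | 1-{(3S,5S)-2,2-dimethyl-5-[(trimethylsilyl)ethynyl]oxolan-3-yl}ethan-1-one | C[Si](C)(C)C#C[C@@H]1C[C@H](C(C)=O)C(C)(C)O1 | intermediate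
8 | (3S,5S)-2,2-dimethyl-5-[(trimethylsilyl)ethynyl]oxolan-3-yl acetate | C[Si](C)(C)C#C[C@@H]1C[C@H](OC(C)=O)C(C)(C)O1 | intermediate
9 | (3S,5S)-5-ethynyl-2,2-dimethyloxolan-3-ol | C#C[C@@H]1C[C@H](O)C(C)(C)O1 | intermediate
10 | {(1E)-2-[(2S,4S)-4-[(dimethylalumanyl)oxy]-5,5-dimethyloxolan-2-yl]prop-1-en-1-yl}dimethylalumane | C[Al](C)/C=C(\C)[C@@H]1C[C@H](O[Al](C)C)C(C)(C)O1 | intermediate
11 | (3S,5S)-5-[(1E)-1-iodoprop-1-en-2-yl]-2,2-dimethyloxolan-3-ol | I/C=C(\C)[C@@H]1C[C@H](O)C(C)(C)O1 | intermediate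
12 | (2E)-3-methylpent-2-en-4-yn-1-ol | C#C/C(C)=C/CO | starting material
13 | (2E)-3-methylpent-2-en-4-ynal | C#C/C(C)=C/C=O | intermediate
14 | methyl 3-methylbut-2-enoate | COC(=O)C=C(C)C | starting material
15 | lithium 1-methoxy-3-methylbuta-1,3-dien-1-olate | [Li+].COC([O-])=CC(C)=C | intermediate
16 | tert-butyl[(1-methoxy-3-methylbuta-1,3-dien-1-yl)oxy]dimethylsilane (ketene acetal geometry undefined) | COC(O[Si](C)(C)C(C)(C)C)=CC(C)=C | intermediate
17 | methyl (2E,5S,6E)-5-hydroxy-3,7-dimethylnona-2,6-dien-8-ynoate | C#C/C(C)=C/[C@@H](O)C/C(C)=C/C(=O)OC | intermediate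
18 | (2E,5S,6E)-3,7-dimethylnona-2,6-dien-8-yne-1,5-diol | C#C/C(C)=C/[C@@H](O)C/C(C)=C/CO | intermediate
19 | (3E,5S,7E)-9-bromo-3,7-dimethylnona-3,7-dien-1-yn-5-ol | C#C/C(C)=C/[C@@H](O)C/C(C)=C/CBr | intermediate
20 | (3E,5S,7E)-9-bromo-3,7-dimethylnona-3,7-dien-1-yn-5-yl acetate | C#C/C(C)=C/[C@@H](OC(C)=O)C/C(C)=C/CBr | intermediate
21 | 2-methylphenol (o-cresol) | Cc1ccccc1O | starting material
22 | sodium 2-methylphenolate | [Na+].Cc1ccccc1[O-] | intermediate
23 | (3E,5S,7E)-9-(2-hydroxy-3-methylphenyl)-3,7-dimethylnona-3,7-dien-1-yn-5-yl acetate | C#C/C(C)=C/[C@@H](OC(C)=O)C/C(C)=C/Cc1cccc(C)c1O | intermediate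
24 | (3E,5S,7E)-9-(2-hydroxy-3-methylphenyl)-3,7-dimethylnona-1,3,7-trien-5-yl acetate | C=C/C(C)=C/[C@@H](OC(C)=O)C/C(C)=C/Cc1cccc(C)c1O | intermediate
25 | (2E,5S,6E)-9-(9-borabicyclo[3.3.1]nonan-9-yl)-1-{2-[(9-borabicyclo[3.3.1]nonan-9-yl)oxy]-3-methylphenyl}-3,7-dimethylnona-2,6-dien-5-yl acetate | CC(=O)O[C@H](/C=C(\C)CCB1C2CCCC1CCC2)C/C(C)=C/Cc1cccc(C)c1OB1C2CCCC1CCC2 | intermediate
26 | (2E,5S,6E,10E)-1-(2-hydroxy-3-methylphenyl)-11-[(2S,4S)-4-hydroxy-5,5-dimethyloxolan-2-yl]-3,7-dimethyldodeca-2,6,10-trien-5-yl acetate | CC(=O)O[C@H](/C=C(\C)CC/C=C(\C)[C@@H]1C[C@H](O)C(C)(C)O1)C/C(C)=C/Cc1cccc(C)c1O | intermediate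
27 | (2E,5S,6E,10E)-11-[(2S,4S)-4-hydroxy-5,5-dimethyloxolan-2-yl]-3,7-dimethyl-1-(5-methyl-3,6-dioxocyclohexa-1,4-dien-1-yl)dodeca-2,6,10-trien-5-yl acetate | CC(=O)O[C@H](/C=C(\C)CC/C=C(\C)[C@@H]1C[C@H](O)C(C)(C)O1)C/C(C)=C/CC1=CC(=O)C=C(C)C1=O | intermediate
28 | (2E,5S,6E,10E)-1-(2,5-dihydroxy-3-methylphenyl)-11-[(2S,4S)-4-hydroxy-5,5-dimethyloxolan-2-yl]-3,7-dimethyldodeca-2,6,10-trien-5-yl acetate (CNP0227918.2) | CC(=O)O[C@H](/C=C(\C)CC/C=C(\C)[C@@H]1C[C@H](O)C(C)(C)O1)C/C(C)=C/Cc1cc(O)cc(C)c1O | target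

## Step count and risks

Total steps: 15. Longest linear sequence: 9 (12 → 13 → 17 → 18 → 19 → 20 → 23 → 24 → 26 → 28; steps 6 and 8–15). The east branch is 7 steps (1–5, 14, 15).

Three steps most likely to fail:

Step 2 (the proposed asymmetric Prins–pinacol ring contraction). The vinyl group is a weak nucleophile, and the mismatched enantiomer of rac-3 may react slowly or with low selectivity, which would cap the yield near 50 % or erode the ee. The fallback uses known chemistry and builds the same oxolane by a 5-endo epoxide opening; it sets out from 4 and comes back at 9. Prenylbarium chloride (from 1-chloro-3-methylbut-2-ene and Rieke barium, THF, −78 °C, α-selective) adds to 4 to give rac-6-methyl-1-(trimethylsilyl)hept-5-en-1-yn-3-ol F1. Buffered Dess–Martin oxidation gives 6-methyl-1-(trimethylsilyl)hept-5-en-1-yn-3-one F2. Noyori transfer hydrogenation with RuCl[(S,S)-TsDPEN](p-cymene) in i-PrOH gives (3S)-6-methyl-1-(trimethylsilyl)hept-5-en-1-yn-3-ol F3. Shi epoxidation of the trisubstituted alkene (the ketone enantiomer that gives the 2S epoxide) gives (2S)-1-[(2S)-3,3-dimethyloxiran-2-yl]-4-(trimethylsilyl)but-3-yn-2-ol F4. Catalytic CSA in CH2Cl2 closes the ring at the tertiary epoxide carbon to (3S,5S)-2,2-dimethyl-5-[(trimethylsilyl)ethynyl]oxolan-3-ol F5, and K2CO3/MeOH removes the silyl group to give 9.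

Step 12 (ortho-C-allylation of sodium 2-methylphenolate). O-allylation or attack on the acetate may dominate. The fallback replaces ambident phenoxide alkylation by directed ortho-metalation and an arylcopper SN2 coupling; it sets out from 21 (with 20) and comes back at 23. MOMCl/i-Pr2NEt converts 21 into 1-(methoxymethoxy)-2-methylbenzene F6. n-BuLi/TMEDA in Et2O lithiates the only free ortho position to [2-(methoxymethoxy)-3-methylphenyl]lithium F7. CuBr·SMe2 at −78 °C gives [2-(methoxymethoxy)-3-methylphenyl]copper F8 (used in excess, since some is consumed by the alkyne C–H). F8 displaces the primary allylic bromide of 20 to give (3E,5S,7E)-9-[2-(methoxymethoxy)-3-methylphenyl]-3,7-dimethylnona-3,7-dien-1-yn-5-yl acetate F9. PPTS in MeOH at 40 °C removes the acetal and gives 23.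

Step 14 (hydroboration of a dienyl acetate beside a free phenol, then Pd(0) next to an allylic acetate). Hydroboration may be unselective, or palladium may ionise the C5 acetate and scramble or lose it. The fallback joins the two halves before the acetate and the arene exist and distinguishes the two secondary alcohols by a silyl ether; it sets out from 11 and 17 and comes back at 26.
- TBSOTf/2,6-lutidine converts 11 into tert-butyl{[(3S,5S)-5-[(1E)-1-iodoprop-1-en-2-yl]-2,2-dimethyloxolan-3-yl]oxy}dimethylsilane F10.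
- Lindlar semihydrogenation of 17 gives methyl (2E,5S,6E)-5-hydroxy-3,7-dimethylnona-2,6,8-trienoate F11.
- 9-BBN hydroboration of F11 and Suzuki coupling with F10 give methyl (2E,5S,6E,10E)-11-[(2S,4S)-4-{[tert-butyl(dimethyl)silyl]oxy}-5,5-dimethyloxolan-2-yl]-5-hydroxy-3,7-dimethyldodeca-2,6,10-trienoate F12.
- DIBAL-H gives (2E,5S,6E,10E)-11-[(2S,4S)-4-{[tert-butyl(dimethyl)silyl]oxy}-5,5-dimethyloxolan-2-yl]-3,7-dimethyldodeca-2,6,10-triene-1,5-diol F13.
- CBr4/PPh3 at −40 °C gives (2E,5S,6E,10E)-1-bromo-11-[(2S,4S)-4-{[tert-butyl(dimethyl)silyl]oxy}-5,5-dimethyloxolan-2-yl]-3,7-dimethyldodeca-2,6,10-trien-5-ol F14.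
- Ac2O/DMAP gives (2E,5S,6E,10E)-1-bromo-11-[(2S,4S)-4-{[tert-butyl(dimethyl)silyl]oxy}-5,5-dimethyloxolan-2-yl]-3,7-dimethyldodeca-2,6,10-trien-5-yl acetate F15.
- Sodium 2-methylphenolate 22 in toluene gives (2E,5S,6E,10E)-11-[(2S,4S)-4-{[tert-butyl(dimethyl)silyl]oxy}-5,5-dimethyloxolan-2-yl]-1-(2-hydroxy-3-methylphenyl)-3,7-dimethyldodeca-2,6,10-trien-5-yl acetate F16.
- HF·pyridine removes the silyl ether and gives 26.

## Further compounds

F1 | step 2 | rac-6-methyl-1-(trimethylsilyl)hept-5-en-1-yn-3-ol | CC(C)=CCC(O)C#C[Si](C)(C)C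
F2 | step 2 | 6-methyl-1-(trimethylsilyl)hept-5-en-1-yn-3-one | CC(C)=CCC(=O)C#C[Si](C)(C)C
F3 | step 2 | (3S)-6-methyl-1-(trimethylsilyl)hept-5-en-1-yn-3-ol | C[Si](C)(C)C#C[C@@H](O)CC=C(C)C
F4 | step 2 | (2S)-1-[(2S)-3,3-dimethyloxiran-2-yl]-4-(trimethylsilyl)but-3-yn-2-ol | C[Si](C)(C)C#C[C@@H](O)C[C@@H]1OC1(C)C
F5 | step 2 | (3S,5S)-2,2-dimethyl-5-[(trimethylsilyl)ethynyl]oxolan-3-ol | C[Si](C)(C)C#C[C@@H]1C[C@H](O)C(C)(C)O1
F6 | step 12 | 1-(methoxymethoxy)-2-methylbenzene | COCOc1ccccc1C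
F7 | step 12 | [2-(methoxymethoxy)-3-methylphenyl]lithium | [Li]c1cccc(C)c1OCOC
F8 | step 12 | [2-(methoxymethoxy)-3-methylphenyl]copper | [Cu]c1cccc(C)c1OCOC
F9 | step 12 | (3E,5S,7E)-9-[2-(methoxymethoxy)-3-methylphenyl]-3,7-dimethylnona-3,7-dien-1-yn-5-yl acetate | C#C/C(C)=C/[C@@H](OC(C)=O)C/C(C)=C/Cc1cccc(C)c1OCOC
F10 | step 14 | tert-butyl{[(3S,5S)-5-[(1E)-1-iodoprop-1-en-2-yl]-2,2-dimethyloxolan-3-yl]oxy}dimethylsilane | I/C=C(\C)[C@@H]1C[C@H](O[Si](C)(C)C(C)(C)C)C(C)(C)O1
F11 | step 14 | methyl (2E,5S,6E)-5-hydroxy-3,7-dimethylnona-2,6,8-trienoate | C=C/C(C)=C/[C@@H](O)C/C(C)=C/C(=O)OC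
F12 | step 14 | methyl (2E,5S,6E,10E)-11-[(2S,4S)-4-{[tert-butyl(dimethyl)silyl]oxy}-5,5-dimethyloxolan-2-yl]-5-hydroxy-3,7-dimethyldodeca-2,6,10-trienoate | COC(=O)/C=C(\C)C[C@H](O)/C=C(\C)CC/C=C(\C)[C@@H]1C[C@H](O[Si](C)(C)C(C)(C)C)C(C)(C)O1
F13 | step 14 | (2E,5S,6E,10E)-11-[(2S,4S)-4-{[tert-butyl(dimethyl)silyl]oxy}-5,5-dimethyloxolan-2-yl]-3,7-dimethyldodeca-2,6,10-triene-1,5-diol | OC/C=C(\C)C[C@H](O)/C=C(\C)CC/C=C(\C)[C@@H]1C[C@H](O[Si](C)(C)C(C)(C)C)C(C)(C)O1
F14 | step 14 | (2E,5S,6E,10E)-1-bromo-11-[(2S,4S)-4-{[tert-butyl(dimethyl)silyl]oxy}-5,5-dimethyloxolan-2-yl]-3,7-dimethyldodeca-2,6,10-trien-5-ol | BrC/C=C(\C)C[C@H](O)/C=C(\C)CC/C=C(\C)[C@@H]1C[C@H](O[Si](C)(C)C(C)(C)C)C(C)(C)O1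
F15 | step 14 | (2E,5S,6E,10E)-1-bromo-11-[(2S,4S)-4-{[tert-butyl(dimethyl)silyl]oxy}-5,5-dimethyloxolan-2-yl]-3,7-dimethyldodeca-2,6,10-trien-5-yl acetate | BrC/C=C(\C)C[C@H](OC(C)=O)/C=C(\C)CC/C=C(\C)[C@@H]1C[C@H](O[Si](C)(C)C(C)(C)C)C(C)(C)O1
F16 | step 14 | (2E,5S,6E,10E)-11-[(2S,4S)-4-{[tert-butyl(dimethyl)silyl]oxy}-5,5-dimethyloxolan-2-yl]-1-(2-hydroxy-3-methylphenyl)-3,7-dimethyldodeca-2,6,10-trien-5-yl acetate | Cc1cccc(C/C=C(\C)C[C@H](OC(C)=O)/C=C(\C)CC/C=C(\C)[C@@H]2C[C@H](O[Si](C)(C)C(C)(C)C)C(C)(C)O2)c1O
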